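A fraction of the charge per hour is the unit to watch when you repeat this run, since the choice between heating and waiting is a choice between rates.

| flask | substrate | partner | temperature | remark | time |
|---|---|---|---|---|---|
| south | 0.50 M | 1 equiv | 90 °C | the very flask that is asked about, followed so far |  |
| south-east | 0.50 M | 0.50 equiv | 75 °C | run made earlier |  |
| flask | 0.50 M | 1.00 equiv | 90 °C |  | 8.0 d |

| south: time / h | south: target / % | south-east: time / h | south-east: target / % |
|---|---|---|---|
| 12.0 | 60 | 2.00 | 5 |
| 20.0 | 66 | 5.00 | 3 |
| 30.0 | 69 | 10.0 | 14 |
| 60.0 | 73 | 15.0 | 16 |
| 96.0 | 77 | 20.0 | 23 |
| 144 | 76 | 30.0 | 36 |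

(standard deviation of a reading: 2 percentage points)

- ochre: at 8.0 d raise the temperature by 10 K, then wait 8.0 d
- grey: at 8.0 d add partner, 50.0 % of the amount charged, then wait 8.0 d
- violet: at 8.0 d take out 90 % of the target then present, then wait 8.0 d
- amber: change nothing and wait 8.0 d more

- what is taken out of target is counted as made
- additions bring no volume worth counting

1. target, in percent of the substrate first charged, at 8.0 d
2. the remedy with the largest gain of target, or "none" below 2 percentage points (ochre / grey / violet / amber / none)
3. target present, with what was taken out counted in, in percent of the substrate first charged, after ochre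
4. target present, with what was taken out counted in, in percent of the substrate first charged, after violet

Replace each early curve by its mean slope. The south run makes target at 0.0500 /h over its first 12.0 h, and the south-east run at 0.0120 /h over its 30.0 h, so the hotter run is faster by a ratio of 4.17 for 15.0 K. Spread evenly over those degrees, the ratio becomes 2.59: this is my heat factor, the multiplier that a rise of 10 K puts on the rate of the flask's tail.

This reckoning carries two errors. The south curve already bends inside its first stretch, so its mean understates the opening rate. The south-east run also had [partner] at half the south value, and if the rate followed [partner] in proportion, the factor would fall to 1.63.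

Now the choice. Ochre clears the margin of 2 percentage points if plain waiting would bring more than 0.77 points in 8.0 d, or 1.2 points with the lower factor. The south tail from 60.0 h to 144 h, carried over 8.0 d, gives 6.9 points, more than either. But that reading carries a scatter of 6.5 points, and the slope is falling. My reckoning is therefore a bet: charge the same flask, and at 8.0 d raise the temperature.

The forecast differs, with 76.5 % now, none as best remedy, 77 % after ochre and 77 % after violet. Its ground: “So the reaction has died, with substrate and partner both left over, rather than reaching equilibrium.”

    substrate ⇌ intermediate A (K = 3.15, k = 0.0455 /h, Ea = 115 kJ/mol, ΔH = −46.0 kJ/mol)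
    substrate → side product (k = 0.0229 /h, Ea = 126 kJ/mol)
    substrate → intermediate B (k = 0.140 /h, Ea = 106 kJ/mol)
    intermediate A ⇌ intermediate C (K = 3.00, k = 0.00861 /h, Ea = 123 kJ/mol, ΔH = −65.0 kJ/mol)
    partner + intermediate B ⇌ intermediate D (K = 2.61 /M, k = 0.159 /M/h, Ea = 103 kJ/mol, ΔH = 8.00 kJ/mol)
    partner + intermediate B → target (k = 2.14 /M/h, Ea = 83.0 kJ/mol)
    (constants at 90 °C)

The flask reads 78.5 % at 8.0 d, the best remedy is ochre, and violet reaches 80.5 %. At that time it still holds 6.98 % of intermediate C and 1.52 % of intermediate A. Amber gains 2.1 points, more than the 0.77 points required. Multiplied by the heat factor of 2.59, that gain becomes 5.4 points, and ochre in fact brings 6 points, reaching 84.4 %.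

The data are simulated with constants of no real substance, noise included.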